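**Plan**

Locants: ring C1 (C=O), C2 (C–CH3) and C3 (epoxide carbons), C4 (CH2), C5 (CH carrying the chain), C6 (CH–O); chain C7(=CH2)–C8H(O)–CH2–CH=C(CH3)2.
Cuts, in retrosynthetic order: the two angelate C–O bonds; the C6–O bond (enolate oxidation); the C7–C8 bond; the isopropenyl C=CH2 of carvone (degraded to C≡CH).
Enabling feature: C7 is an sp2 carbon bearing =CH2 and flanked by ring carbon C5 and carbinol C8, i.e. a 2-substituted allylic alcohol. C7 and its CH2 map onto a terminal alkyne and C8 onto an aldehyde, so one branch-selective reductive alkyne–aldehyde coupling makes the bond, the exo-methylene and C8, and delivers C8–O already silylated.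
Forward order: the cyclohexane ring is taken intact from (R)-carvone and only the oxirane is closed (directed O-transfer); isopropenyl becomes ethynyl; coupling with 4-methylpent-3-enal joins the chain; then C1 ketone, C6–OH and both angelates.
Stereochemistry: C5 from (R)-carvone; C1 (temporary) by Luche reduction; C2/C3 by OH-directed epoxidation cis to the C5 substituent; C6 by enolate oxidation anti to the C5 chain; C8 by the chiral NHC on nickel.

Key step: step 7

Remark: 4-methylpent-3-enal is assumed not to be a stock item and is made fresh in step 6. Which antipode of the C2-symmetric NHC gives 8S cannot be predicted here, so both would be tried and the 8S-selective one used.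

**Step 1**
Reactants: 1 (R)-(−)-carvone
Product: 2 (−)-cis-carveol [(1R,5R); OH cis to isopropenyl]
Conditions: NaBH4, CeCl3·7H2O, MeOH, 0 °C
Reagents that add atoms: none
Why: Luche 1,2-reduction: hydride adds to C1 axially on the half-chair that keeps the C5 isopropenyl equatorial, which should give the equatorial alcohol cis to isopropenyl (1R) and leave both alkenes untouched.

**Step 2**
Reactants: 2 (−)-cis-carveol
Product: 3 cis-carveol 2,3-epoxide [(1R,2R,4S,6S)-1-methyl-4-(prop-1-en-2-yl)-7-oxabicyclo[4.1.0]heptan-2-ol; epoxide O, OH and isopropenyl on one ring face]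
Conditions: VO(acac)2 (cat.), t-BuOOH (decane), CH2Cl2, 0 °C → rt
Reagents that add atoms: tert-butyl hydroperoxide, CC(C)(C)OO
Why: Vanadium-catalyzed hydroxyl-directed epoxidation: the C1–O–V peroxo complex delivers oxygen to the adjacent C2=C3 bond on the face of the hydroxyl, so the epoxide (C2, C3) should form cis to C1–OH and hence cis to the C5 substituent, while the remote isopropenyl alkene is not activated.

**Step 3**
Reactants: 3 cis-carveol 2,3-epoxide
Product: 4 triethylsilyl ether of 3
Conditions: Et3SiCl, imidazole, DMAP (cat.), DMF, 0 °C → rt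
Reagents that add atoms: chlorotriethylsilane, CC[Si](Cl)(CC)CC
Why: Standard silylation of a secondary alcohol; the TES ether keeps C1 at the alcohol oxidation level through the amide-base and nickel steps and can later be cleaved in the presence of a TIPS ether.

**Step 4**
Reactants: 4 triethylsilyl ether of 3
Product: 5 methyl ketone (acetyl at C5 in place of isopropenyl; ring unchanged)
Conditions: O3, CH2Cl2, −78 °C; then PPh3, −78 °C → rt
Reagents that add atoms: ozone, [O-][O+]=O
Why: Ozonolysis with reductive work-up of the only C=C bond left cleaves the isopropenyl group to the methyl ketone; the neutral conditions leave the now enolizable C5 centre, the epoxide and the silyl ether untouched.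

**Step 5**
Reactants: 5 methyl ketone
Product: 8 terminal alkyne (ethynyl at C5; ring unchanged), via enol phosphate 6 (not isolated), via lithium acetylide 7 (not isolated)
Conditions: LDA (1.1 equiv), THF, −78 °C; ClP(O)(OEt)2, −78 °C → rt; then LDA (2.3 equiv), THF, −78 → 0 °C; aq NH4Cl
Reagents that add atoms: none
Why: One-pot methyl ketone to terminal alkyne conversion through the kinetic enol phosphate (deprotonation at CH3 rather than at the hindered C5 methine, O-phosphorylation, amide-induced β-elimination of phosphate to the acetylide), a sequence with close precedent on cyclohexyl methyl ketone, so C5 should keep its configuration.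

**Step 6**
Reactants: 9 4-methylpent-3-en-1-ol
Product: 10 4-methylpent-3-enal
Conditions: Dess–Martin periodinane, NaHCO3, CH2Cl2, 0 °C → rt; used at once as a solution
Reagents that add atoms: none
Why: Dess–Martin oxidation under buffered, non-basic conditions should give the β,γ-unsaturated aldehyde without migration of the double bond into conjugation.

**Step 7**
Reactants: 8 terminal alkyne; 10 4-methylpent-3-enal
Product: 11 (8S)-branched allylic triisopropylsilyl ether [C5–C7(=CH2)–C8H(OTIPS)–CH2CH=CMe2; C1–OTES and epoxide as in 8]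
Conditions: Ni(cod)2 (10 mol %), bulky C2-symmetric chiral NHC (4,5-diphenylimidazolin-2-ylidene with 2,6-disubstituted N-aryl groups, preformed from its HBF4 salt and KOt-Bu, 10 mol %), iPr3SiH (2 equiv), THF, rt, slow addition of 10
Reagents that add atoms: triisopropylsilane, CC(C)[SiH](C(C)C)C(C)C
Why: Ni(0)–NHC binds alkyne 8 and aldehyde 10 and undergoes oxidative cyclization to an oxanickelacyclopentene in which the bulky N-aryl groups push the large ring substituent of the alkyne onto the carbon remote from nickel, so the aldehyde carbon bonds to the internal alkyne carbon (C7) and the terminal CH sits on nickel; σ-bond metathesis of the Ni–O bond with iPr3SiH and C–H reductive elimination then release the 2-substituted allylic silyl ether and Ni(0). The closest known reaction type is the nickel-catalyzed reductive coupling of aldehydes with terminal alkynes in which large NHC ligands reverse the usual linear selectivity, together with its variants using C2-symmetric chiral NHCs. No ring of the product is closed; the five-membered nickelacycle is transient. The one new stereocentre, C8, is set by the chiral NHC, which selects the aldehyde face in the oxidative cyclization; the resident C5 centre is separated from C8 by the sp2 carbon C7 and should exert only a minor match/mismatch effect. The step needs branched over linear regioselectivity, aldehyde face selectivity, and chemoselectivity for the alkyne–aldehyde pair over the trisubstituted epoxide, the silyl ether and the trisubstituted alkene of 10. The α-branched alkyne terminus, the absence of other π-acceptors in 8, a base-free preformed catalyst and slow addition of the aldehyde are meant to secure these.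

**Step 8**
Reactants: 11 (8S)-branched allylic triisopropylsilyl ether
Product: 12 C1 alcohol (TES removed; TIPS kept)
Conditions: HF·pyridine, pyridine, THF, 0 °C
Reagents that add atoms: none
Why: Fluoride desilylation distinguishes silyl ethers by bulk: the triethylsilyl ether should be cleaved by buffered HF·pyridine at 0 °C much faster than the secondary triisopropylsilyl ether, and the buffered medium spares the epoxide.

**Step 9**
Reactants: 12 C1 alcohol
Product: 13 α,β-epoxy ketone (C1=O; C6 still CH2)
Conditions: Dess–Martin periodinane, NaHCO3, CH2Cl2, rt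
Reagents that add atoms: none
Why: Dess–Martin oxidation of the secondary epoxy alcohol under buffered conditions; C2 is quaternary, so no stereocentre next to the new carbonyl can epimerize.

**Step 10**
Reactants: 13 α,β-epoxy ketone
Product: 15 C6 α-hydroxy ketone (OH trans to the C5 chain), via potassium enolate 14 (not isolated)
Conditions: KHMDS, THF, −78 °C; then 2-(phenylsulfonyl)-3-phenyloxaziridine, −78 °C; aq NH4Cl
Reagents that add atoms: 2-(phenylsulfonyl)-3-phenyloxaziridine, O=S(=O)(c1ccccc1)N1OC1c1ccccc1
Why: Enolate oxidation with an N-sulfonyloxaziridine: C2 is quaternary, so KHMDS can enolize only toward C6, and the oxygen should be delivered to C6 on the face opposite the bulky C5 side chain, giving the trans (diequatorial, also thermodynamically preferred) 5,6-relationship without epoxidizing the isolated alkenes.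

**Step 11**
Reactants: 15 C6 α-hydroxy ketone
Product: 16 C6,C8 diol
Conditions: Bu4NF, AcOH (1:1), THF, 0 °C → rt
Reagents that add atoms: none
Why: Fluoride cleavage of the remaining silyl ether; buffering with acetic acid keeps the medium non-basic so that the α-ketol (C6 epimerization, ketol shift) and the epoxy ketone are not endangered.

**Step 12**
Reactants: 16 C6,C8 diol; 17 angelic acid
Product: 18 target bis-angelate CNP0271744.2
Conditions: angelic acid, 2,4,6-trichlorobenzoyl chloride, Et3N, toluene, rt → 80 °C (mixed anhydride); then 16, 80 °C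
Reagents that add atoms: angelic acid (17), C/C=C(/C)C(=O)O
Why: Yamaguchi-type esterification: both alcohols attack the less hindered angeloyl carbonyl of the preformed mixed anhydride in one operation, and the absence of nucleophilic catalysts (no DMAP) is meant to prevent Z-to-E isomerization of angelate to tiglate.

**Compound list**

1 | (R)-(−)-carvone | C=C(C)[C@@H]1CC=C(C)C(=O)C1 | starting material
2 | (−)-cis-carveol, (1R,5R) | C=C(C)[C@@H]1CC=C(C)[C@H](O)C1 | intermediate
3 | cis-carveol 2,3-epoxide, (1R,2R,4S,6S)-1-methyl-4-(prop-1-en-2-yl)-7-oxabicyclo[4.1.0]heptan-2-ol | C=C(C)[C@@H]1C[C@@H]2O[C@]2(C)[C@H](O)C1 | intermediate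
4 | triethylsilyl ether of 3 | C=C(C)[C@@H]1C[C@@H]2O[C@]2(C)[C@H](O[Si](CC)(CC)CC)C1 | intermediate
5 | methyl ketone (C5 acetyl; OTES, epoxide O and acetyl all cis) | CC(=O)[C@@H]1C[C@@H]2O[C@]2(C)[C@H](O[Si](CC)(CC)CC)C1 | intermediate
6 | enol diethyl phosphate of 5 | C=C(OP(=O)(OCC)OCC)[C@@H]1C[C@@H]2O[C@]2(C)[C@H](O[Si](CC)(CC)CC)C1 | intermediate
7 | lithium acetylide of 8 | [Li+].[C-]#C[C@@H]1C[C@@H]2O[C@]2(C)[C@H](O[Si](CC)(CC)CC)C1 | intermediate
8 | terminal alkyne (C5 ethynyl; OTES, epoxide O and ethynyl all cis) | C#C[C@@H]1C[C@@H]2O[C@]2(C)[C@H](O[Si](CC)(CC)CC)C1 | intermediate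
9 | 4-methylpent-3-en-1-ol | CC(C)=CCCO | starting material
10 | 4-methylpent-3-enal | CC(C)=CCC=O | intermediate
11 | (8S)-branched allylic TIPS ether, C1–OTES | C=C([C@H](CC=C(C)C)O[Si](C(C)C)(C(C)C)C(C)C)[C@@H]1C[C@@H]2O[C@]2(C)[C@H](O[Si](CC)(CC)CC)C1 | intermediate
12 | C1 alcohol, C8–OTIPS | C=C([C@H](CC=C(C)C)O[Si](C(C)C)(C(C)C)C(C)C)[C@@H]1C[C@@H]2O[C@]2(C)[C@H](O)C1 | intermediate
13 | α,β-epoxy ketone, C8–OTIPS | C=C([C@H](CC=C(C)C)O[Si](C(C)C)(C(C)C)C(C)C)[C@@H]1C[C@@H]2O[C@]2(C)C(=O)C1 | intermediate
14 | potassium enolate of 13 (C1=C6) | C=C([C@H](CC=C(C)C)O[Si](C(C)C)(C(C)C)C(C)C)[C@@H]1C[C@@H]2O[C@]2(C)C([O-])=C1.[K+] | intermediate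
15 | C6 α-hydroxy ketone (OH trans to C5 chain), C8–OTIPS | C=C([C@H](CC=C(C)C)O[Si](C(C)C)(C(C)C)C(C)C)[C@@H]1C[C@@H]2O[C@]2(C)C(=O)[C@H]1O | intermediate
16 | C6,C8 diol | C=C([C@H](CC=C(C)C)O)[C@@H]1C[C@@H]2O[C@]2(C)C(=O)[C@H]1O | intermediate
17 | angelic acid, (Z)-2-methylbut-2-enoic acid | C/C=C(/C)C(=O)O | starting material
18 | target, (1S,3S,4S,6S)-4-[(3S)-3-angeloyloxy-6-methylhepta-1,5-dien-2-yl]-1-methyl-2-oxo-7-oxabicyclo[4.1.0]heptan-3-yl angelate | C=C([C@H](CC=C(C)C)OC(=O)/C(C)=C\C)[C@@H]1C[C@@H]2O[C@]2(C)C(=O)[C@H]1OC(=O)/C(C)=C\C | target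

**Step count**

Total steps: 12. Longest linear sequence: 11 (steps 1–5 and 7–12); step 6 is a one-step side branch.

**Steps most likely to fail**

Step 7. The coupling may lose branched regioselectivity or face selectivity at C8, or the β,γ-unsaturated aldehyde may isomerize or oligomerize before it is consumed. The fallback makes the same bond by a chromium-mediated addition. It sets out from methyl ketone 5, which is converted (KHMDS, THF, −78 °C; PhNTf2) into the kinetic enol triflate F1. A catalytic asymmetric Nozaki–Hiyama–Kishi coupling of F1 with aldehyde 10 (CrCl2 cat., NiCl2 cat., chiral oxazoline–sulfonamide ligand, Mn, Cp2ZrCl2, LiCl, MeCN) would give the (8S)-allylic alcohol F2. Silylation of F2 (TIPSOTf, 2,6-lutidine, CH2Cl2, −78 °C) returns to the route at 11.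

Step 10. The strongly basic medium may degrade the α,β-epoxy ketone (enolate-triggered epoxide opening or ring contraction), the enolate may add to the sulfonimine by-product, or face selectivity at C6 may be insufficient on the advanced intermediate. The fallback introduces the C6 oxygen first and sets out from carvone 1. Enolization (LDA, THF, −78 °C) and oxidation with the same oxaziridine would give trans-6-hydroxycarvone F3, which is silylated (TBSCl, imidazole, DMF) to the TBS ether F4. F4 is then taken through the operations of steps 1–5 and 7–9: Luche reduction to the allylic alcohol F5, directed epoxidation to the epoxy alcohol F6, silylation to the TES ether F7, ozonolysis to the methyl ketone F8, phosphorylation to the enol phosphate F9 and elimination to the alkyne F10, nickel coupling with 10 to the bis-silylated coupling product F11, selective TES cleavage to the C1 alcohol F12 and oxidation to the protected ketol F13. Global desilylation of F13 (Bu4NF, AcOH, THF) returns to the route at 16.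

Step 12. Acylation of the hindered C6 ketol hydroxyl may stay incomplete, the angeloyl groups may isomerize to tiglates, or C6 may epimerize or suffer acyl migration under hot amine base. The fallback builds the Z double bonds on the molecule instead of transferring them. Diol 16 is esterified with 2-[bis(2,2,2-trifluoroethoxy)phosphoryl]propanoic acid (DCC, DMAP cat., CH2Cl2) to the bis(phosphonopropionate) F14. A twofold Z-selective Horner–Wadsworth–Emmons olefination of F14 (Still–Gennari variant: KHMDS, 18-crown-6, THF, −78 °C; acetaldehyde) returns to the route at 18.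

**Further compounds**

F1 | step 7 | enol triflate of 5 | C=C(OS(=O)(=O)C(F)(F)F)[C@@H]1C[C@@H]2O[C@]2(C)[C@H](O[Si](CC)(CC)CC)C1
F2 | step 7 | (8S)-allylic alcohol, C1–OTES | C=C([C@H](CC=C(C)C)O)[C@@H]1C[C@@H]2O[C@]2(C)[C@H](O[Si](CC)(CC)CC)C1
F3 | step 10 | trans-6-hydroxycarvone | C=C(C)[C@@H]1CC=C(C)C(=O)[C@H]1O
F4 | step 10 | TBS ether of F3 | C=C(C)[C@@H]1CC=C(C)C(=O)[C@H]1O[Si](C)(C)C(C)(C)C
F5 | step 10 | allylic alcohol (C1–OH trans to C6–OTBS, cis to isopropenyl) | C=C(C)[C@@H]1CC=C(C)[C@H](O)[C@H]1O[Si](C)(C)C(C)(C)C
F6 | step 10 | epoxy alcohol (epoxide cis to C1–OH) | C=C(C)[C@@H]1C[C@@H]2O[C@]2(C)[C@H](O)[C@H]1O[Si](C)(C)C(C)(C)C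
F7 | step 10 | TES ether of F6 | C=C(C)[C@@H]1C[C@@H]2O[C@]2(C)[C@H](O[Si](CC)(CC)CC)[C@H]1O[Si](C)(C)C(C)(C)C
F8 | step 10 | methyl ketone, C6–OTBS | CC(=O)[C@@H]1C[C@@H]2O[C@]2(C)[C@H](O[Si](CC)(CC)CC)[C@H]1O[Si](C)(C)C(C)(C)C
F9 | step 10 | enol diethyl phosphate of F8 | C=C(OP(=O)(OCC)OCC)[C@@H]1C[C@@H]2O[C@]2(C)[C@H](O[Si](CC)(CC)CC)[C@H]1O[Si](C)(C)C(C)(C)C
F10 | step 10 | alkyne, C6–OTBS | C#C[C@@H]1C[C@@H]2O[C@]2(C)[C@H](O[Si](CC)(CC)CC)[C@H]1O[Si](C)(C)C(C)(C)C
F11 | step 10 | bis-silylated coupling product, C1–OTES, C6–OTBS, C8–OTIPS | C=C([C@H](CC=C(C)C)O[Si](C(C)C)(C(C)C)C(C)C)[C@@H]1C[C@@H]2O[C@]2(C)[C@H](O[Si](CC)(CC)CC)[C@H]1O[Si](C)(C)C(C)(C)C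
F12 | step 10 | C1 alcohol, C6–OTBS, C8–OTIPS | C=C([C@H](CC=C(C)C)O[Si](C(C)C)(C(C)C)C(C)C)[C@@H]1C[C@@H]2O[C@]2(C)[C@H](O)[C@H]1O[Si](C)(C)C(C)(C)C
F13 | step 10 | protected ketol, C6–OTBS, C8–OTIPS | C=C([C@H](CC=C(C)C)O[Si](C(C)C)(C(C)C)C(C)C)[C@@H]1C[C@@H]2O[C@]2(C)C(=O)[C@H]1O[Si](C)(C)C(C)(C)C
F14 | step 12 | bis(phosphonopropionate) of 16 (phosphonate α-carbons as epimer mixtures) | C=C([C@H](CC=C(C)C)OC(=O)C(C)P(=O)(OCC(F)(F)F)OCC(F)(F)F)[C@@H]1C[C@@H]2O[C@]2(C)C(=O)[C@H]1OC(=O)C(C)P(=O)(OCC(F)(F)F)OCC(F)(F)F
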